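Slowness is the first thing about the north-east flask: after 30.0 h, 68% of the substrate still stands, and the question is what the remaining 30.0 h add.

| flask | substrate | gas phase | catalyst | added ligand | remark | time |
|---|---|---|---|---|---|---|
| north-east | 0.20 M | 11 mM (held) | 1 mM | 0.66 mM | the very flask that is asked about, followed so far |  |
| south-east | 0.20 M | 11 mM (held) | 1 mM | 0.99 mM | run made earlier |  |
| flask | 0.20 M | 11 mM (held) | 1.0 mM | 0.66 mM |  | 2.5 d |

- north-east (time / h: product / %, substrate / %): 5.00: 11, 93; 10.0: 13, 83; 15.0: 19, 81; 20.0: 25, 78; 25.0: 27, 73; 30.0: 30, 68
- south-east (time / d: product / %, substrate / %): 0.208: 10, 93; 0.333: 9, 88; 0.500: 10, 86; 0.833: 24, 82; 1.67: 33, 70; 2.50: 42, 60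

(readings scatter by 2 percentage points)

- the product standing at 2.5 d, as a percentage of the substrate charged
- concentration of dissolved gas in solution at 30 h, in percent of saturation
- the change that raises the amount of product at 2.5 d, in percent of the substrate charged most ("none" if none brings more than 2 percentage points) (violet / red / green / none)
- amount of product at 2.5 d, in percent of the substrate charged, after red

- violet: doubling the amount of catalyst, all else as stated
- red: doubling the transfer coefficient of the gas phase, all else as stated
- green: doubling the saturation concentration of gas phase, all else as stated

- at the start none of the gas phase is in solution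

The 30 h reading is the large part of the answer, so Anna and Ben reckon just the correction, from the substrate readings, and both start at 10.0 h, past the quick first stretch. Anna holds that gas enters at a fixed pace, so the substrate falls on a straight line. It lost 15 percentage points in 20.0 h; prolonged, that gives 54.5% product at 2.5 d.

Ben holds that dissolved gas and catalyst stand steady, so the loss follows c(substrate), the pseudo-first-order case. From the same readings he gets 0.00997 h⁻¹, and that is k, the fractional rate: ln of the ratio of two substrate readings, divided by the time between them. Decaying the 30 h reading at k gives 49.6% product.

The south-east run, with more added ligand, has two nearly equal late stretches. Its substrate drops 12 points, then 10 points, while its k reads 0.189 d⁻¹, then 0.186 d⁻¹. With a scatter of 2 points per reading, that merely leans Ben's way, but I reckon with him.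

The forecast gives 47%, lower than Ben's number, with dissolved gas at 70% of saturation, green as the best change and 52% after red, and it holds that “Transfer is therefore only mildly limiting”.

The flask gives 51.1%, which is 1.5 points above Ben's curve and 3.4 points below Anna's line. Dissolved gas stands at 97.5% of saturation at 30 h; red gives 51.6%, while violet adds 31 points, more than green or red. Anna's line keeps, in this flask after 10.0 h, stretches that are short against 1/k, like the 20.0 h she read it from. Carried on from the 49% of substrate left, k leaves 0.225% at 25.0 d; the flask holds 0.104%.

    gas phase ⇌ dissolved gas, rate k1*(csat - [dissolved gas]) (kL = 8.24 h⁻¹)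
    substrate + dissolved gas + catalyst → catalyst + product (k = 1790 L² mol⁻² h⁻¹)
    dissolved gas ⇌ dormant form (K = 7.10, k = 0.0399 h⁻¹)
    catalyst + added ligand ⇌ idle complex (K = 2950 L mol⁻¹, k = 122 L mol⁻¹ h⁻¹)
    dissolved gas → decomposed reagent (k = 0.0337 h⁻¹)

The neighbour read at 6.0 d has the same charges, and k from the 30 h reading gives it 78.2% product. The computed flask stands at 81.1%.

The readings stem from a simulated flask for an exercise; scatter was added.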